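Each target costs one nucleophile and each over-reaction product two, so the nucleophile spent can be reckoned from the rows below.

all flasks: electrophile 0.10 M

| flask | nucleophile | remark | time |
|---|---|---|---|
| Sunday's | 1.4 equiv (fed, over 40 h) | run made earlier; the fed solution adds 0.25 times the starting volume |  |
| Thursday's | 2.3 equiv (fed, over 40 h) | run made earlier; the fed solution adds 0.25 times the starting volume |  |
| alpha | 1.20 equiv (fed, over 40 h) | the fed solution adds 0.25 times the starting volume | 2.5 d |
| beta | 1.80 equiv (fed, over 40 h) | the fed solution adds 0.25 times the starting volume | 2.5 d |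

| run | time / h | electrophile / % | target / % | over-reaction product / % |
|---|---|---|---|---|
| Sunday's | 6.00 | 94.4 | 5.1 | 0.5 |
| Sunday's | 12.0 | 85.9 | 11.7 | 2.0 |
| Sunday's | 20.0 | 74.9 | 18.5 | 7.2 |
| Sunday's | 25.0 | 68.4 | 20.9 | 11.9 |
| Sunday's | 30.0 | 61.9 | 21.8 | 15.7 |
| Thursday's | 2.50 | 98.4 | 2.1 | 0.5 |
| Thursday's | 5.00 | 93.7 | 6.0 | 0.8 |
| Thursday's | 8.00 | 86.6 | 11.5 | 2.2 |
| Thursday's | 15.0 | 71.3 | 19.9 | 9.2 |
| Thursday's | 30.0 | 44.3 | 22.3 | 34.6 |

(readings scatter by 0.3 percentage points)

* which of these there is most of at the end, counted by the electrophile in it, alpha (target / electrophile / over-reaction product)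
* which of these there is most of at the end, counted by the electrophile in it, beta (target / electrophile / over-reaction product)
* amount of the one of these that there is most of at the end, in percent of the electrophile charged, alpha
* amount of the one of these that there is most of at the end, in percent of the electrophile charged, beta

Thursday's rows test that count. Around 8.00 h the electrophile falls at 0.0273 h⁻¹, and around 15.0 h at 0.0305 h⁻¹. Dividing by the nucleophile fed minus that count gives 0.0908 h⁻¹ and then 0.0635 h⁻¹, a fall. So nucleophile is vanishing unseen.

Suppose one more nucleophile is lost per electrophile converted. Then 16.7% and 19.2% remain, and the quotients become 0.164 h⁻¹ and 0.158 h⁻¹, nearly level. On that supposition the bill is 2 c(target) + 3 c(over-reaction product).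

The last rows supply the frozen term: c(target) stands at 21.8% on Sunday's run and 22.3% on Thursday's. Suppose the bill meets the charge by 2.5 d. On this bill nucleophile is the limiting reagent, because beta's 1.80 equiv pays for 64.8% of what full conversion costs.

The over-reaction estimate, charge minus twice the frozen target, divided by 3, gives alpha 25.1%, leaving electrophile 52.6%. Beta gets 45.1%, leaving 32.6%.

The forecast, weighing whether “the nucleophile is lost”, says electrophile at 49.5% for alpha and over-reaction product at 48% for beta. It names the same leaders, with numbers differing from this reckoning.

Alpha ends with electrophile at 49.7% and beta with over-reaction product at 49.0%.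

    electrophile + nucleophile → acid set free + target (k = 1.56 M⁻¹ h⁻¹)
    nucleophile + acid set free ⇌ protonated nucleophile, settled at all times (K = 2100 M⁻¹)
    nucleophile + target → over-reaction product (k = 3.60 M⁻¹ h⁻¹)

Alpha's over-reaction product stands at 27.5% against the estimate's 25.1%, and the neighbour with 2.00 equiv holds 56.4% against 51.8%. Alpha's electrophile half-life by the first step is 0.15 d with the whole charge counted, shorter than the 2.5 d, but 10 d at the asked time, longer than it, when 1.9% of alpha's nucleophile remains unbound beside 0.0319 M of protonated nucleophile and 0.00831 M of acid set free.

The runs are calculated for substances that don't exist, noise included.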